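**Retrosynthetic overview**

- The target is traced back to its 8-iodo congener. The C8–I bond, on the ring-A carbon between O1 and the 7-OH, is not in the target: it is a temporary block for the ring closure and is removed last by hydrodeiodination.
- The 8-iodo congener is traced back to an isomeric open bis-ether of the diaryl-propane-1,3-dione. One thermal operation builds the pyran ring on ring A (atoms O1, C2, C3, C4, C4a, C8a; bonds C4–C4a and O1–C2) by propargyl Claisen shift, [1,5]-H shift and oxa-6π closure. The same operation makes the C3'–CH2 bond of the prenyl group on the 4-hydroxyphenyl ring by an allyl Claisen shift.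
- The bis-ether is cut at the C(O)–CH2 bond of the propane-1,3-dione: crossed Claisen condensation of an iodinated aryl methyl ketone with a methyl benzoate, each carrying its C5 unit on oxygen.
- Both O-bound C5 units come from one reagent, 3-chloro-3-methylbut-1-yne (the benzoate one after Lindlar semireduction). Iodination of 2,4-dihydroxyacetophenone installs the block.
- Ring order: both benzene rings are bought; the only ring formed is the pyran ring, in the key step.

Key step: step 6

Remark on the chemistry: the target has no stereocentre and no stereogenic double bond, so it is achiral and the constitution alone defines the single compound asked for.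

**Step 1**
Reactants: 1 2,4-dihydroxyacetophenone
Product: 2 1-(2,4-dihydroxy-3-iodophenyl)ethanone
Conditions: I2 (0.4 equiv), HIO3 (0.2 equiv), EtOH–H2O, 35–40 °C
Reagents that add atoms: iodine, II; iodic acid, OI(=O)=O
Why: Electrophilic aromatic iodination, with iodic acid re-oxidizing the iodide so that all iodine is used and water is the only co-product, should go to C3, the position ortho to both hydroxyl groups; this installs the temporary blocking iodine.

**Step 2**
Reactants: 2 1-(2,4-dihydroxy-3-iodophenyl)ethanone; 3 3-chloro-3-methylbut-1-yne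
Product: 4 1-[2-hydroxy-3-iodo-4-(2-methylbut-3-yn-2-yloxy)phenyl]ethanone
Conditions: K2CO3, KI (cat.), acetone, reflux, N2 (no copper salt)
Reagents that add atoms: 3-chloro-3-methylbut-1-yne (3), C#CC(C)(C)Cl
Why: Base-mediated O-alkylation of a phenoxide by a tertiary propargylic chloride should take only the more acidic, non-chelated 4-OH, because the 2-OH is held in the hydrogen bond to the acetyl group; copper is left out to avoid alkyne/aryl iodide coupling.

**Step 3**
Reactants: 5 methyl 4-hydroxybenzoate; 3 3-chloro-3-methylbut-1-yne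
Product: 6 methyl 4-(2-methylbut-3-yn-2-yloxy)benzoate
Conditions: K2CO3, KI (cat.), CuI (cat.), acetone, reflux, N2
Reagents that add atoms: 3-chloro-3-methylbut-1-yne (3), C#CC(C)(C)Cl
Why: The same phenoxide O-alkylation with the tertiary propargylic chloride, here copper-assisted, on the single phenol of the ester.

**Step 4**
Reactants: 6 methyl 4-(2-methylbut-3-yn-2-yloxy)benzoate
Product: 7 methyl 4-(2-methylbut-3-en-2-yloxy)benzoate
Conditions: H2 (1 atm), Lindlar catalyst, quinoline, EtOAc, rt
Reagents that add atoms: none
Why: Lindlar semihydrogenation of the terminal alkyne should stop at the vinyl group and leave the ester and the tertiary aryl ether untouched.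

**Step 5**
Reactants: 4 1-[2-hydroxy-3-iodo-4-(2-methylbut-3-yn-2-yloxy)phenyl]ethanone; 7 methyl 4-(2-methylbut-3-en-2-yloxy)benzoate
Product: 8 1-[2-hydroxy-3-iodo-4-(2-methylbut-3-yn-2-yloxy)phenyl]-3-[4-(2-methylbut-3-en-2-yloxy)phenyl]propane-1,3-dione
Conditions: LiHMDS (3.3 equiv), THF, −78 °C to rt; AcOH quench at 0 °C
Reagents that add atoms: none
Why: Crossed Claisen condensation: the lithium phenoxide–enolate of 4 attacks the non-enolizable ester 7, the third equivalent of base deprotonates the diketone and drives the equilibrium, and both tertiary ethers and the aryl iodide should survive amide base at or below room temperature and the mild acetic acid quench.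

**Step 6**
Reactants: 8 1-[2-hydroxy-3-iodo-4-(2-methylbut-3-yn-2-yloxy)phenyl]-3-[4-(2-methylbut-3-en-2-yloxy)phenyl]propane-1,3-dione
Product: 12 1-(7-hydroxy-8-iodo-2,2-dimethyl-2H-chromen-6-yl)-3-[4-hydroxy-3-(3-methylbut-2-en-1-yl)phenyl]propane-1,3-dione, via prenylphenol propargyl ether 9 (not isolated), via allenylphenol 10 (not isolated), via (Z)-o-quinone methide 11 (not isolated)
Conditions: degassed PhNEt2 (0.05 M), 120 °C then 170 °C, Ar, sealed tube
Reagents that add atoms: none
Why: Two pericyclic sequences run in one flask: on ring B the aryl 1,1-dimethylallyl ether undergoes an aromatic Claisen [3,3] shift and re-aromatizes to the C3' prenyl phenol (9), and on ring A the aryl propargyl ether undergoes a Claisen [3,3] shift to the free ortho carbon (the future C4a), enolizes to the allenylphenol 10 and passes by a [1,5]-H shift from the phenolic O–H to the o-quinone methide 11. The pyran ring (O1, C2, C3, C4, C4a, C8a) is then closed by a thermal disrotatory oxa-6π electrocyclization of 11, which forms the O1–C2 bond and restores the aromaticity of ring A. The closest known reaction types are the thermal cyclization of aryl 1,1-dimethylpropargyl ethers to 2,2-dimethyl-2H-chromenes and the ortho-Claisen rearrangement of aryl 1,1-dimethylallyl ethers to o-prenylphenols, both established for para-acyl aryl ethers, as is the use of an iodine substituent between the two oxygens to turn the annulation to the linear isomer. No stereocentre is formed; the Z geometry of the exocyclic alkene of 11 that the ring closure needs follows from the cyclic transition state of the [1,5]-H shift. The step needs regioselectivity on ring A, since the hydrogen-bonded 2-hydroxyaryl ketone would otherwise direct the [3,3] shift to the carbon between the two oxygens and give the angular pyran; the iodine at that carbon leaves only the future C4a open, while on ring B the two ortho positions are equivalent and the tertiary ether carbon guarantees a normal, not a reverse, prenyl group. The weakly basic aniline solvent should hold back acid-induced fragmentation of the tertiary ethers and cyclodehydration of the o-hydroxyaryl diketone.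

**Step 7**
Reactants: 12 1-(7-hydroxy-8-iodo-2,2-dimethyl-2H-chromen-6-yl)-3-[4-hydroxy-3-(3-methylbut-2-en-1-yl)phenyl]propane-1,3-dione
Product: 13 Glyinflanin C, 1-(7-hydroxy-2,2-dimethyl-2H-chromen-6-yl)-3-[4-hydroxy-3-(3-methylbut-2-en-1-yl)phenyl]propane-1,3-dione
Conditions: Pd(PPh3)4 (5 mol %), HCO2Na (3 equiv), DMF, 80 °C
Reagents that add atoms: none
Why: Palladium-catalysed transfer hydrogenolysis (oxidative addition into C–I, formate to Pd–H with loss of CO2, reductive elimination) should act only on the aryl iodide, the one site open to oxidative addition, and leave the trisubstituted and chromene alkenes, the phenols and the diketone unchanged.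

**Compound list**

1 | 2,4-dihydroxyacetophenone | CC(=O)c1ccc(O)cc1O | starting material
2 | 1-(2,4-dihydroxy-3-iodophenyl)ethanone | CC(=O)c1ccc(O)c(I)c1O | intermediate
3 | 3-chloro-3-methylbut-1-yne | C#CC(C)(C)Cl | starting material
4 | 1-[2-hydroxy-3-iodo-4-(2-methylbut-3-yn-2-yloxy)phenyl]ethanone | CC(=O)c1ccc(OC(C)(C)C#C)c(I)c1O | intermediate
5 | methyl 4-hydroxybenzoate | COC(=O)c1ccc(O)cc1 | starting material
6 | methyl 4-(2-methylbut-3-yn-2-yloxy)benzoate | COC(=O)c1ccc(OC(C)(C)C#C)cc1 | intermediate
7 | methyl 4-(2-methylbut-3-en-2-yloxy)benzoate | COC(=O)c1ccc(OC(C)(C)C=C)cc1 | intermediate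
8 | 1-[2-hydroxy-3-iodo-4-(2-methylbut-3-yn-2-yloxy)phenyl]-3-[4-(2-methylbut-3-en-2-yloxy)phenyl]propane-1,3-dione | C#CC(C)(C)Oc1ccc(C(=O)CC(=O)c2ccc(OC(C)(C)C=C)cc2)c(O)c1I | intermediate
9 | 1-[2-hydroxy-3-iodo-4-(2-methylbut-3-yn-2-yloxy)phenyl]-3-[4-hydroxy-3-(3-methylbut-2-en-1-yl)phenyl]propane-1,3-dione (not isolated) | C#CC(C)(C)Oc1ccc(C(=O)CC(=O)c2ccc(O)c(CC=C(C)C)c2)c(O)c1I | intermediate
10 | 1-[2,4-dihydroxy-3-iodo-5-(3-methylbuta-1,2-dien-1-yl)phenyl]-3-[4-hydroxy-3-(3-methylbut-2-en-1-yl)phenyl]propane-1,3-dione (not isolated) | CC(C)=C=Cc1cc(C(=O)CC(=O)c2ccc(O)c(CC=C(C)C)c2)c(O)c(I)c1O | intermediate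
11 | 1-[(3Z)-6-hydroxy-5-iodo-3-(3-methylbut-2-en-1-ylidene)-4-oxocyclohexa-1,5-dien-1-yl]-3-[4-hydroxy-3-(3-methylbut-2-en-1-yl)phenyl]propane-1,3-dione (o-quinone methide, not isolated) | CC(C)=C/C=C1\C(=O)C(I)=C(O)C(C(=O)CC(=O)c2ccc(O)c(CC=C(C)C)c2)=C1 | intermediate
12 | 1-(7-hydroxy-8-iodo-2,2-dimethyl-2H-chromen-6-yl)-3-[4-hydroxy-3-(3-methylbut-2-en-1-yl)phenyl]propane-1,3-dione | CC(C)=CCc1cc(C(=O)CC(=O)c2cc3c(c(I)c2O)OC(C)(C)C=C3)ccc1O | intermediate
13 | Glyinflanin C, 1-(7-hydroxy-2,2-dimethyl-2H-chromen-6-yl)-3-[4-hydroxy-3-(3-methylbut-2-en-1-yl)phenyl]propane-1,3-dione | CC(C)=CCc1cc(C(=O)CC(=O)c2cc3c(cc2O)OC(C)(C)C=C3)ccc1O | target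

**Step count**

Total step count: 7. Longest linear sequence: 5 steps (steps 1, 2, 5, 6, 7); the benzoate branch (steps 3, 4) joins at step 5.

**Steps most likely to fail**

Step 6 (key step). At the temperature the propargyl ether needs, the o-hydroxyaryl 1,3-diketone may cyclodehydrate to a flavone. The tertiary allyl ether may fragment with loss of isoprene instead of rearranging. The [3,3] shift on ring A may also go ipso to the iodinated carbon with loss of iodine. The fallback sets out from 4 and comes back to the route at 12; it moves the ring-A annulation in front of the diketone formation, so that the diketone never sees more than about 110 °C. Ketone 4 is heated in N,N-diethylaniline at 180 °C to give 1-(7-hydroxy-8-iodo-2,2-dimethyl-2H-chromen-6-yl)ethanone F1. Crossed Claisen condensation of F1 with ester 7 (LiHMDS, THF) should then give 1-(7-hydroxy-8-iodo-2,2-dimethyl-2H-chromen-6-yl)-3-[4-(2-methylbut-3-en-2-yloxy)phenyl]propane-1,3-dione F2. Heating F2 in toluene at 110 °C should trigger only the low-barrier allyl Claisen shift and give 12.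

Step 5. The terminal alkyne may be partly lithiated and the acetylide may add to the ester. The hindered phenoxide–enolate may also acylate slowly, so that retro-Claisen cleavage of the product competes. The fallback sets out from 2 and comes back at 8; it acylates before it etherifies, so that no alkyne is present when the strong base is used. The trilithium salt of 2 (LiHMDS, 4.3 equiv, THF) is condensed with 7 to give 1-(2,4-dihydroxy-3-iodophenyl)-3-[4-(2-methylbut-3-en-2-yloxy)phenyl]propane-1,3-dione F3. The non-chelated and most acidic 4-OH of F3 is then alkylated with 3 (K2CO3, KI, acetone, reflux) to give 8.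

Step 7. Palladium hydride may move the prenyl double bond into conjugation with the arene or reduce the C3=C4 alkene, and the diketonate may bind the catalyst and stall the reduction. The fallback sets out from 4 and comes back at 13; it removes the iodine at the fragment stage, once the ring closure it controls is done. 1-(7-Hydroxy-8-iodo-2,2-dimethyl-2H-chromen-6-yl)ethanone F1, made from 4 as in the first fallback, is hydrodeiodinated (Pd(PPh3)4, HCO2Na, DMF, 80 °C) to 1-(7-hydroxy-2,2-dimethyl-2H-chromen-6-yl)ethanone F4. Condensation of F4 with 7 (LiHMDS, THF) should give 1-(7-hydroxy-2,2-dimethyl-2H-chromen-6-yl)-3-[4-(2-methylbut-3-en-2-yloxy)phenyl]propane-1,3-dione F5. The allyl Claisen shift of F5 in toluene at 110 °C then gives 13.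

**Further compounds**

F1 | step 6 | 1-(7-hydroxy-8-iodo-2,2-dimethyl-2H-chromen-6-yl)ethanone | CC(=O)c1cc2c(c(I)c1O)OC(C)(C)C=C2
F2 | step 6 | 1-(7-hydroxy-8-iodo-2,2-dimethyl-2H-chromen-6-yl)-3-[4-(2-methylbut-3-en-2-yloxy)phenyl]propane-1,3-dione | C=CC(C)(C)Oc1ccc(C(=O)CC(=O)c2cc3c(c(I)c2O)OC(C)(C)C=C3)cc1
F3 | step 5 | 1-(2,4-dihydroxy-3-iodophenyl)-3-[4-(2-methylbut-3-en-2-yloxy)phenyl]propane-1,3-dione | C=CC(C)(C)Oc1ccc(C(=O)CC(=O)c2ccc(O)c(I)c2O)cc1
F4 | step 7 | 1-(7-hydroxy-2,2-dimethyl-2H-chromen-6-yl)ethanone | CC(=O)c1cc2c(cc1O)OC(C)(C)C=C2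
F5 | step 7 | 1-(7-hydroxy-2,2-dimethyl-2H-chromen-6-yl)-3-[4-(2-methylbut-3-en-2-yloxy)phenyl]propane-1,3-dione | C=CC(C)(C)Oc1ccc(C(=O)CC(=O)c2cc3c(cc2O)OC(C)(C)C=C3)cc1
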